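**Strategy.** The plan rests on closing the 1,2-dioxane last, at its O1–O2 bond. That bond joins the oxygen on secondary C3 to the oxygen on tertiary C6, and because C3 and C6 are the ends of a four-carbon run (C3–C4–C5–C6), both oxygens can first be installed as ordinary carbinols with full stereocontrol. In the key step an acyclic 3,6-bis(aminooxy) chain, carrying all five stereocentres, the (E)-C11–C12 alkene and a silyl-protected C1 alcohol, is oxidised so that the two nitrogens couple and leave as N2, the two oxygens joining to form the six-membered ring in one operation without touching either C–O bond.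

Key step: step 21

Remark: carbons are numbered C1 (carboxyl carbon) to C14 along the longest chain, so C3, C4 and C6 carry the same locants in the chain and in the 1,2-dioxane ring (O1 on C6, O2 on C3).
Remark: C1 is carried as a triisopropylsilyl ether, because a smaller silyl group 1,3 to the C3 potassium alkoxide could migrate from oxygen to oxygen during the O-amination; 3,3-di-tert-butyloxaziridine is a known reagent made in one operation from the ketimine and a peracid.

**Side chain (C7–C14)**

Step 1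
Reactants: 1 (E)-pent-2-enal
Product: 2 (3S,4E)-hept-4-en-3-ol
Conditions: Et2Zn (1.5 equiv), (−)-MIB (4 mol %), hexane/toluene, 0 °C; aq NH4Cl
Reagents that add atoms: diethylzinc, CC[Zn]CC
Why: Amino-alcohol-catalysed enantioselective 1,2-addition of a dialkylzinc to an aldehyde is dependable for (E)-enals, and the (2S)-configured morpholinoisoborneol ligand steers ethyl transfer to the carbonyl face that gives the (S)-carbinol, the same sense it shows for benzaldehyde.

Step 2
Reactants: 2 (3S,4E)-hept-4-en-3-ol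
Product: 3 (3S,4E)-hept-4-en-3-yl pyridine-2-carboxylate
Conditions: picolinic acid, DCC, DMAP (cat.), CH2Cl2, 0 °C → rt
Reagents that add atoms: picolinic acid, OC(=O)c1ccccn1
Why: Steglich esterification acylates the carbinol oxygen only, so the C–O bond and the (S) centre are untouched and the alcohol gains a chelating leaving group.

Step 3
Reactants: 4 (R)-3-bromo-2-methylpropan-1-ol
Product: 5 (R)-(3-bromo-2-methylpropoxy)(tert-butyl)dimethylsilane
Conditions: TBSCl, imidazole, DMF, rt
Reagents that add atoms: tert-butyldimethylsilyl chloride, CC(C)(C)[Si](C)(C)Cl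
Why: Routine silylation of a primary alcohol with a silyl chloride and imidazole masks the hydroxyl so that the bromide can be turned into a Grignard reagent, and the stereocentre is not involved.

Step 4
Reactants: 5 (R)-(3-bromo-2-methylpropoxy)(tert-butyl)dimethylsilane, 3 (3S,4E)-hept-4-en-3-yl pyridine-2-carboxylate
Product: 8 tert-butyl{[(2S,4R,5E)-4-ethyl-2-methyloct-5-en-1-yl]oxy}dimethylsilane, via Grignard reagent 6 (not isolated), via magnesium dialkylcuprate 7 (not isolated)
Conditions: 5 (2.2 equiv), Mg, THF, 40 °C; CuBr·SMe2 (1.1 equiv), THF/Et2O, −78 °C; then 3, −78 → −30 °C; aq NH4Cl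
Reagents that add atoms: none
Why: Copper-mediated anti-SN2′ allylic substitution, in which the cuprate attacks the γ-carbon (C10) on the face opposite to the magnesium-chelated picolinate from the conformer that keeps the carbinol hydrogen in the alkene plane, so the (S)-carbinol centre is relayed into (R)-C10 by 1,3-chirality transfer and the transposed C11–C12 alkene is formed (E), while the C8 centre of the nucleophile is untouched.

Step 5
Reactants: 8 tert-butyl{[(2S,4R,5E)-4-ethyl-2-methyloct-5-en-1-yl]oxy}dimethylsilane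
Product: 9 (2S,4R,5E)-4-ethyl-2-methyloct-5-en-1-ol
Conditions: TBAF, THF, 0 °C → rt
Reagents that add atoms: none
Why: Fluoride-induced cleavage of the silyl ether frees the primary alcohol without affecting the alkene or either stereocentre.

Step 6
Reactants: 9 (2S,4R,5E)-4-ethyl-2-methyloct-5-en-1-ol
Product: 10 (3E,5R,7S)-5-ethyl-8-iodo-7-methyloct-3-ene
Conditions: I2, PPh3, imidazole, CH2Cl2, 0 °C
Reagents that add atoms: iodine, II
Why: Appel-type iodination converts the primary alcohol into the iodide by SN2 displacement at a non-stereogenic carbon, giving the halide needed for clean iodine–lithium exchange.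

**Main chain (C1–C6) and assembly**

Step 7
Reactants: 11 propane-1,3-diol
Product: 12 3-[(triisopropylsilyl)oxy]propan-1-ol
Conditions: NaH (1.0 equiv), THF, rt; TIPSCl, 0 °C → rt
Reagents that add atoms: triisopropylsilyl chloride, CC(C)[Si](Cl)(C(C)C)C(C)C
Why: Monosilylation through the sparingly soluble monosodium alkoxide of the symmetrical diol gives the mono-ether selectively, and the bulky triisopropylsilyl group is chosen because it resists oxygen-to-oxygen migration, hydride and strong base later on.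

Step 8
Reactants: 12 3-[(triisopropylsilyl)oxy]propan-1-ol
Product: 13 3-[(triisopropylsilyl)oxy]propanal
Conditions: TEMPO (10 mol %), PhI(OAc)2 (1.1 equiv), CH2Cl2, rt
Reagents that add atoms: none
Why: Oxoammonium (TEMPO) oxidation with PhI(OAc)2 as terminal oxidant stops at the aldehyde in anhydrous CH2Cl2 and leaves the silyl ether intact.

Step 9
Reactants: 14 (R)-4-benzyl-1,3-thiazolidine-2-thione, 15 butanoyl chloride
Product: 16 1-[(4R)-4-benzyl-2-thioxo-1,3-thiazolidin-3-yl]butan-1-one
Conditions: Et3N, DMAP (cat.), CH2Cl2, 0 °C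
Reagents that add atoms: none
Why: N-Acylation of the thiazolidinethione with the acid chloride installs the butanoyl unit whose α-carbon becomes C4 and whose carbonyl carbon becomes C5.

Step 10
Reactants: 16 1-[(4R)-4-benzyl-2-thioxo-1,3-thiazolidin-3-yl]butan-1-one, 13 3-[(triisopropylsilyl)oxy]propanal
Product: 18 (2R,3S)-1-[(4R)-4-benzyl-2-thioxo-1,3-thiazolidin-3-yl]-2-ethyl-3-hydroxy-5-[(triisopropylsilyl)oxy]pentan-1-one, via chlorotitanium enolate 17 (not isolated)
Conditions: TiCl4 (1.05 equiv), i-Pr2NEt (1.1 equiv), NMP (1.0 equiv), CH2Cl2, 0 °C; then 13, −78 → 0 °C; aq NH4Cl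
Reagents that add atoms: none
Why: Titanium-mediated thiazolidinethione aldol (Crimmins aldol), in which soft enolisation gives the (Z)-chlorotitanium enolate and, with NMP occupying the free site on titanium, addition runs through the non-chelated chair-like Zimmerman–Traxler transition state with the aldehyde approaching the enolate face remote from the benzyl group, setting the C4 ethyl centre and the C3 carbinol syn in the auxiliary-controlled "Evans-syn" sense, that is (2R,3S) in the adduct.

Step 11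
Reactants: 18 (2R,3S)-1-[(4R)-4-benzyl-2-thioxo-1,3-thiazolidin-3-yl]-2-ethyl-3-hydroxy-5-[(triisopropylsilyl)oxy]pentan-1-one
Product: 19 (2R,3S)-1-[(4R)-4-benzyl-2-thioxo-1,3-thiazolidin-3-yl]-2-ethyl-3-[(triethylsilyl)oxy]-5-[(triisopropylsilyl)oxy]pentan-1-one
Conditions: TESOTf, 2,6-lutidine, CH2Cl2, −78 °C
Reagents that add atoms: triethylsilyl trifluoromethanesulfonate, CC[Si](CC)(CC)OS(=O)(=O)C(F)(F)F
Why: Silylation with the silyl triflate and a hindered base protects the hindered C3 hydroxyl at low temperature without retro-aldol cleavage, and the bulky silyl ether should also discourage coordination of zirconium in step 15.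

Step 12
Reactants: 19 (2R,3S)-1-[(4R)-4-benzyl-2-thioxo-1,3-thiazolidin-3-yl]-2-ethyl-3-[(triethylsilyl)oxy]-5-[(triisopropylsilyl)oxy]pentan-1-one
Product: 20 (2R,3S)-2-ethyl-3-[(triethylsilyl)oxy]-5-[(triisopropylsilyl)oxy]pentanal
Conditions: i-Bu2AlH (1.2 equiv), CH2Cl2, −78 °C; aq potassium sodium tartrate
Reagents that add atoms: none
Why: Reductive cleavage of the N-acyl thiazolidinethione with one hydride gives the aldehyde directly because the tetrahedral aluminium adduct survives until work-up, and the low temperature keeps the α-centre (C4) from epimerising.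

Step 13
Reactants: 20 (2R,3S)-2-ethyl-3-[(triethylsilyl)oxy]-5-[(triisopropylsilyl)oxy]pentanal
Product: 21 (3S,4S)-1,1-dibromo-3-ethyl-4-[(triethylsilyl)oxy]-6-[(triisopropylsilyl)oxy]hex-1-ene
Conditions: CBr4, PPh3, Zn, CH2Cl2, 0 °C → rt
Reagents that add atoms: carbon tetrabromide, BrC(Br)(Br)Br
Why: Corey–Fuchs dibromo-olefination (a Wittig reaction of the dibromomethylene ylide) converts the aldehyde into the 1,1-dibromoalkene, zinc keeping the medium free of acidic phosphorus bromides so that the silyl ethers and C4 are safe.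

Step 14
Reactants: 21 (3S,4S)-1,1-dibromo-3-ethyl-4-[(triethylsilyl)oxy]-6-[(triisopropylsilyl)oxy]hex-1-ene
Product: 23 (3S,4S)-4-ethyl-3-[(triethylsilyl)oxy]-1-[(triisopropylsilyl)oxy]oct-5-yne, via lithium acetylide 22 (not isolated)
Conditions: n-BuLi (2.2 equiv), THF, −78 °C; EtI (5 equiv), DMPU, −78 °C → rt
Reagents that add atoms: iodoethane, CCI
Why: Second stage of the Corey–Fuchs sequence, in which bromine–lithium exchange, Fritsch–Buttenberg–Wiechell rearrangement and deprotonation give the lithium acetylide, which is alkylated by iodoethane in the presence of the dipolar cosolvent to place the future C6 ethyl group.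

Step 15
Reactants: 23 (3S,4S)-4-ethyl-3-[(triethylsilyl)oxy]-1-[(triisopropylsilyl)oxy]oct-5-yne
Product: 25 (3S,4S,5E)-4-ethyl-6-iodo-3-[(triethylsilyl)oxy]-1-[(triisopropylsilyl)oxy]oct-5-ene, via alkenylzirconocene chloride 24 (not isolated)
Conditions: Cp2Zr(H)Cl (2.5 equiv), THF, 50 °C; I2, 0 °C
Reagents that add atoms: iodine, II
Why: Hydrozirconation adds H and Zr syn across the alkyne and, under equilibrating conditions (excess reagent, warming), zirconium should settle on C6 next to the small ethyl group and away from the branched C4, so that iodinolysis with retention gives the (E)-iodide with iodine trans to C4.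

Step 16
Reactants: 10 (3E,5R,7S)-5-ethyl-8-iodo-7-methyloct-3-ene, 25 (3S,4S,5E)-4-ethyl-6-iodo-3-[(triethylsilyl)oxy]-1-[(triisopropylsilyl)oxy]oct-5-ene
Product: 28 (3S,4S,5E,8S,10R,11E)-4,6,10-triethyl-8-methyl-3-[(triethylsilyl)oxy]-1-[(triisopropylsilyl)oxy]tetradeca-5,11-diene, via alkyllithium 26 (not isolated), via lithium borinate 27 (not isolated)
Conditions: 10 (1.3 equiv), t-BuLi (2.6 equiv), Et2O, −78 °C; 9-MeO-9-BBN, THF, −78 °C → rt; then 25, Pd(dppf)Cl2 (5 mol %), AsPh3, Cs2CO3, DMF/H2O, rt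
Reagents that add atoms: none
Why: B-alkyl Suzuki–Miyaura coupling, in which iodine–lithium exchange at −78 °C outruns 5-exo cyclisation of the hexenyllithium, the derived borinate transfers its primary alkyl group to the alkenylpalladium iodide formed by oxidative addition of zerovalent palladium, and reductive elimination joins C7 to C6 with retention of alkene geometry to give the (E)-trisubstituted C5–C6 alkene.

Step 17
Reactants: 28 (3S,4S,5E,8S,10R,11E)-4,6,10-triethyl-8-methyl-3-[(triethylsilyl)oxy]-1-[(triisopropylsilyl)oxy]tetradeca-5,11-diene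
Product: 29 (3S,4S,5E,8S,10R,11E)-4,6,10-triethyl-8-methyl-1-[(triisopropylsilyl)oxy]tetradeca-5,11-dien-3-ol
Conditions: PPTS (0.1 equiv), MeOH/CH2Cl2, 0 °C
Reagents that add atoms: none
Why: Acid-catalysed methanolysis removes the triethylsilyl ether far faster than the bulkier triisopropylsilyl ether, freeing the C3 hydroxyl needed to direct the next step.

Step 18
Reactants: 29 (3S,4S,5E,8S,10R,11E)-4,6,10-triethyl-8-methyl-1-[(triisopropylsilyl)oxy]tetradeca-5,11-dien-3-ol
Product: 30 (3S,4R,5R,6R,8S,10R,11E)-5,6-epoxy-4,6,10-triethyl-8-methyl-1-[(triisopropylsilyl)oxy]tetradec-11-en-3-ol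
Conditions: VO(acac)2 (5 mol %), t-BuOOH (1.5 equiv, in decane), CH2Cl2, 0 °C → rt
Reagents that add atoms: tert-butyl hydroperoxide, CC(C)(C)OO
Why: Hydroxyl-directed vanadium-catalysed epoxidation of a homoallylic alcohol, in which the C3 vanadate ester delivers the peroxide oxygen intramolecularly so that only the C5–C6 alkene reacts, and because 1,3-allylic strain with the C6 ethyl group holds the C4–H bond in the alkene plane the C3 arm sits on one face and oxygen is delivered to that face, which for the (E)-alkene and the (4S) centre corresponds to the (5R,6R)-epoxide.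

Step 19
Reactants: 30 (3S,4R,5R,6R,8S,10R,11E)-5,6-epoxy-4,6,10-triethyl-8-methyl-1-[(triisopropylsilyl)oxy]tetradec-11-en-3-ol
Product: 31 (3S,4S,6R,8S,10R,11E)-4,6,10-triethyl-8-methyl-1-[(triisopropylsilyl)oxy]tetradec-11-ene-3,6-diol
Conditions: LiEt3BH (3 equiv), THF, 0 °C → rt
Reagents that add atoms: none
Why: Nucleophilic hydride opens the trisubstituted epoxide by SN2 attack at the less substituted C5, so C5 becomes CH2 and the C6–O bond is untouched, leaving C6 as the (R)-configured tertiary carbinol of a 3,6-diol.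

Step 20
Reactants: 31 (3S,4S,6R,8S,10R,11E)-4,6,10-triethyl-8-methyl-1-[(triisopropylsilyl)oxy]tetradec-11-ene-3,6-diol
Product: 32 (3S,4S,6R,8S,10R,11E)-3,6-bis(aminooxy)-4,6,10-triethyl-8-methyl-1-[(triisopropylsilyl)oxy]tetradec-11-ene
Conditions: KH (2.4 equiv), DMPU, 0 °C → rt; 3,3-di-tert-butyloxaziridine (2.6 equiv), −40 °C → rt
Reagents that add atoms: 3,3-di-tert-butyloxaziridine, CC(C)(C)C1(C(C)(C)C)NO1
Why: Electrophilic amination of alkoxides, in which each potassium alkoxide attacks the nitrogen of the N–H oxaziridine and the hindered di-tert-butyl ketone that is released cannot condense with the new aminooxy groups, and since only O–N bonds are formed C3 and C6 keep their configurations.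

Step 21
Reactants: 32 (3S,4S,6R,8S,10R,11E)-3,6-bis(aminooxy)-4,6,10-triethyl-8-methyl-1-[(triisopropylsilyl)oxy]tetradec-11-ene
Product: 35 triisopropyl{2-[(3S,4S,6R)-4,6-diethyl-6-[(2S,4R,5E)-4-ethyl-2-methyloct-5-en-1-yl]-1,2-dioxan-3-yl]ethoxy}silane, via cyclic dialkoxyhydrazine 33 (not isolated), via cyclic cis-hyponitrite 34 (not isolated)
Conditions: PhI(OAc)2 (2.2 equiv), CH2Cl2, −20 °C → rt, 32 added slowly to a final 0.002 M, dark
Reagents that add atoms: none
Why: Proposed new method: PhI(OAc)2 should oxidise one aminooxy group to an electrophilic nitrogen species (an O-nitrene or its N-iodanyl equivalent) that the second aminooxy nitrogen captures to give the cyclic 1,2-dialkoxyhydrazine 33, and a second equivalent should dehydrogenate this to the eight-membered hyponitrite 34, whose ring forces the N=N bond to be cis. Such a cis-hyponitrite should lose N2 well below room temperature, leaving oxyl radicals on C3 and C6 as a singlet pair held 1,4 on the C3–C6 chain, and their radical–radical recombination forms the O1–O2 bond and closes the six-membered 1,2-dioxane (a ring contraction from eight to six atoms by extrusion, not a cyclisation onto carbon). The closest known reactions are the oxidative N–N coupling of O-alkylhydroxylamines to dialkyl hyponitrites and the thermal decomposition of hyponitrites, in which part of the caged alkoxyl pair collapses to the dialkyl peroxide. No stereocentre is created and neither C–O bond is broken, so the C3 and C6 configurations fixed in steps 10, 18 and 19 are carried through unchanged. The selectivity that matters is kinetic, since O–O collapse must beat β-scission at the tertiary C6 oxyl, 1,5-hydrogen transfer and disproportionation through the C3–H bond, and the simultaneous birth of both radicals as one spin-paired, tethered pair is what should secure this, while high dilution keeps the N–N coupling intramolecular.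

Step 22
Reactants: 35 triisopropyl{2-[(3S,4S,6R)-4,6-diethyl-6-[(2S,4R,5E)-4-ethyl-2-methyloct-5-en-1-yl]-1,2-dioxan-3-yl]ethoxy}silane
Product: 36 2-[(3S,4S,6R)-4,6-diethyl-6-[(2S,4R,5E)-4-ethyl-2-methyloct-5-en-1-yl]-1,2-dioxan-3-yl]ethan-1-ol
Conditions: TBAF, AcOH (1:1), THF, 0 °C → rt
Reagents that add atoms: none
Why: Acetic-acid-buffered fluoride cleaves the primary silyl ether under nearly neutral conditions, which avoids base-induced Kornblum–DeLaMare fragmentation of the peroxide at the C3–H bond.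

Step 23
Reactants: 36 2-[(3S,4S,6R)-4,6-diethyl-6-[(2S,4R,5E)-4-ethyl-2-methyloct-5-en-1-yl]-1,2-dioxan-3-yl]ethan-1-ol
Product: 38 2-[(3S,4S,6R)-4,6-diethyl-6-[(2S,4R,5E)-4-ethyl-2-methyloct-5-en-1-yl]-1,2-dioxan-3-yl]acetic acid, via aldehyde 37 (not isolated)
Conditions: TEMPO (0.2 equiv), PhI(OAc)2 (2.5 equiv), MeCN/H2O (1:1), rt
Reagents that add atoms: water, O
Why: TEMPO/PhI(OAc)2 oxidation in aqueous MeCN takes the primary alcohol through the aldehyde and its hydrate to the carboxylic acid under mildly acidic conditions, so the β-peroxy carbonyl compounds are never exposed to base that could open the ring by β-elimination, and the alkene and the O–O bond are inert to the oxoammonium oxidant.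

**Compound list**

1 | (E)-pent-2-enal | CC/C=C/C=O | starting material
2 | (3S,4E)-hept-4-en-3-ol | CC/C=C/[C@@H](O)CC | intermediate
3 | (3S,4E)-hept-4-en-3-yl pyridine-2-carboxylate | CC/C=C/[C@@H](OC(=O)c1ccccn1)CC | intermediate
4 | (R)-3-bromo-2-methylpropan-1-ol | BrC[C@H](C)CO | starting material
5 | (R)-(3-bromo-2-methylpropoxy)(tert-butyl)dimethylsilane | BrC[C@H](C)CO[Si](C)(C)C(C)(C)C | intermediate
6 | (R)-{3-[(tert-butyldimethylsilyl)oxy]-2-methylpropyl}magnesium bromide | Br[Mg]C[C@H](C)CO[Si](C)(C)C(C)(C)C | intermediate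
7 | bromomagnesium bis{(R)-3-[(tert-butyldimethylsilyl)oxy]-2-methylpropyl}cuprate | C[C@H](CO[Si](C)(C)C(C)(C)C)C[Cu-]C[C@H](C)CO[Si](C)(C)C(C)(C)C.[Mg+]Br | intermediate
8 | tert-butyl{[(2S,4R,5E)-4-ethyl-2-methyloct-5-en-1-yl]oxy}dimethylsilane | CC/C=C/[C@H](CC)C[C@H](C)CO[Si](C)(C)C(C)(C)C | intermediate
9 | (2S,4R,5E)-4-ethyl-2-methyloct-5-en-1-ol | CC/C=C/[C@H](CC)C[C@H](C)CO | intermediate
10 | (3E,5R,7S)-5-ethyl-8-iodo-7-methyloct-3-ene | CC/C=C/[C@H](CC)C[C@H](C)CI | intermediate
11 | propane-1,3-diol | OCCCO | starting material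
12 | 3-[(triisopropylsilyl)oxy]propan-1-ol | OCCCO[Si](C(C)C)(C(C)C)C(C)C | intermediate
13 | 3-[(triisopropylsilyl)oxy]propanal | O=CCCO[Si](C(C)C)(C(C)C)C(C)C | intermediate
14 | (R)-4-benzyl-1,3-thiazolidine-2-thione | S=C1N[C@H](Cc2ccccc2)CS1 | starting material
15 | butanoyl chloride | CCCC(Cl)=O | starting material
16 | 1-[(4R)-4-benzyl-2-thioxo-1,3-thiazolidin-3-yl]butan-1-one | CCCC(=O)N1C(=S)SC[C@H]1Cc1ccccc1 | intermediate
17 | (Z)-trichlorotitanium enolate of 16 | CC/C=C(\O[Ti](Cl)(Cl)Cl)N1C(=S)SC[C@H]1Cc1ccccc1 | intermediate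
18 | (2R,3S)-1-[(4R)-4-benzyl-2-thioxo-1,3-thiazolidin-3-yl]-2-ethyl-3-hydroxy-5-[(triisopropylsilyl)oxy]pentan-1-one | O=C(N1C(=S)SC[C@H]1Cc1ccccc1)[C@H](CC)[C@H](CCO[Si](C(C)C)(C(C)C)C(C)C)O | intermediate
19 | (2R,3S)-1-[(4R)-4-benzyl-2-thioxo-1,3-thiazolidin-3-yl]-2-ethyl-3-[(triethylsilyl)oxy]-5-[(triisopropylsilyl)oxy]pentan-1-one | O=C(N1C(=S)SC[C@H]1Cc1ccccc1)[C@H](CC)[C@H](CCO[Si](C(C)C)(C(C)C)C(C)C)O[Si](CC)(CC)CC | intermediate
20 | (2R,3S)-2-ethyl-3-[(triethylsilyl)oxy]-5-[(triisopropylsilyl)oxy]pentanal | O=C[C@H](CC)[C@H](CCO[Si](C(C)C)(C(C)C)C(C)C)O[Si](CC)(CC)CC | intermediate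
21 | (3S,4S)-1,1-dibromo-3-ethyl-4-[(triethylsilyl)oxy]-6-[(triisopropylsilyl)oxy]hex-1-ene | BrC(Br)=C[C@H](CC)[C@H](CCO[Si](C(C)C)(C(C)C)C(C)C)O[Si](CC)(CC)CC | intermediate
22 | {(3S,4S)-3-ethyl-4-[(triethylsilyl)oxy]-6-[(triisopropylsilyl)oxy]hex-1-yn-1-yl}lithium | [Li]C#C[C@H](CC)[C@H](CCO[Si](C(C)C)(C(C)C)C(C)C)O[Si](CC)(CC)CC | intermediate
23 | (3S,4S)-4-ethyl-3-[(triethylsilyl)oxy]-1-[(triisopropylsilyl)oxy]oct-5-yne | CCC#C[C@H](CC)[C@H](CCO[Si](C(C)C)(C(C)C)C(C)C)O[Si](CC)(CC)CC | intermediate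
24 | alkenylzirconocene chloride from 23 (Cp2ZrCl on C6, syn to the new H on C5; cyclopentadienyl rings drawn σ-bound) | CC/C([Zr](Cl)(C1C=CC=C1)C1C=CC=C1)=C\[C@H](CC)[C@H](CCO[Si](C(C)C)(C(C)C)C(C)C)O[Si](CC)(CC)CC | intermediate
25 | (3S,4S,5E)-4-ethyl-6-iodo-3-[(triethylsilyl)oxy]-1-[(triisopropylsilyl)oxy]oct-5-ene | CC/C(I)=C\[C@H](CC)[C@H](CCO[Si](C(C)C)(C(C)C)C(C)C)O[Si](CC)(CC)CC | intermediate
26 | [(2R,4R,5E)-4-ethyl-2-methyloct-5-en-1-yl]lithium | CC/C=C/[C@H](CC)C[C@H](C)C[Li] | intermediate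
27 | lithium 9-[(2R,4R,5E)-4-ethyl-2-methyloct-5-en-1-yl]-9-methoxy-9-borabicyclo[3.3.1]nonan-9-uide | CC/C=C/[C@H](CC)C[C@H](C)C[B-]1(OC)C2CCCC1CCC2.[Li+] | intermediate
28 | (3S,4S,5E,8S,10R,11E)-4,6,10-triethyl-8-methyl-3-[(triethylsilyl)oxy]-1-[(triisopropylsilyl)oxy]tetradeca-5,11-diene | CC/C=C/[C@H](CC)C[C@H](C)C/C(CC)=C/[C@H](CC)[C@H](CCO[Si](C(C)C)(C(C)C)C(C)C)O[Si](CC)(CC)CC | intermediate
29 | (3S,4S,5E,8S,10R,11E)-4,6,10-triethyl-8-methyl-1-[(triisopropylsilyl)oxy]tetradeca-5,11-dien-3-ol | CC/C=C/[C@H](CC)C[C@H](C)C/C(CC)=C/[C@H](CC)[C@H](CCO[Si](C(C)C)(C(C)C)C(C)C)O | intermediate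
30 | (3S,4R,5R,6R,8S,10R,11E)-5,6-epoxy-4,6,10-triethyl-8-methyl-1-[(triisopropylsilyl)oxy]tetradec-11-en-3-ol | CC/C=C/[C@H](CC)C[C@H](C)C[C@@]1(CC)O[C@@H]1[C@H](CC)[C@H](CCO[Si](C(C)C)(C(C)C)C(C)C)O | intermediate
31 | (3S,4S,6R,8S,10R,11E)-4,6,10-triethyl-8-methyl-1-[(triisopropylsilyl)oxy]tetradec-11-ene-3,6-diol | CC/C=C/[C@H](CC)C[C@H](C)C[C@](O)(CC)C[C@H](CC)[C@H](CCO[Si](C(C)C)(C(C)C)C(C)C)O | intermediate
32 | (3S,4S,6R,8S,10R,11E)-3,6-bis(aminooxy)-4,6,10-triethyl-8-methyl-1-[(triisopropylsilyl)oxy]tetradec-11-ene | CC/C=C/[C@H](CC)C[C@H](C)C[C@](ON)(CC)C[C@H](CC)[C@H](CCO[Si](C(C)C)(C(C)C)C(C)C)ON | intermediate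
33 | cyclic N,N′-dialkoxyhydrazine (1,4,2,3-dioxadiazocane spanning the C3 and C6 oxygens) | CC/C=C/[C@H](CC)C[C@H](C)C[C@]1(CC)C[C@H](CC)[C@H](CCO[Si](C(C)C)(C(C)C)C(C)C)ONNO1 | intermediate
34 | cyclic cis-hyponitrite (eight-membered O–N=N–O ring spanning C3 and C6) | CC/C=C/[C@H](CC)C[C@H](C)C[C@]1(CC)C[C@H](CC)[C@H](CCO[Si](C(C)C)(C(C)C)C(C)C)O/N=N\O1 | intermediate
35 | triisopropyl{2-[(3S,4S,6R)-4,6-diethyl-6-[(2S,4R,5E)-4-ethyl-2-methyloct-5-en-1-yl]-1,2-dioxan-3-yl]ethoxy}silane | CC/C=C/[C@H](CC)C[C@H](C)C[C@]1(CC)C[C@H](CC)[C@H](CCO[Si](C(C)C)(C(C)C)C(C)C)OO1 | intermediate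
36 | 2-[(3S,4S,6R)-4,6-diethyl-6-[(2S,4R,5E)-4-ethyl-2-methyloct-5-en-1-yl]-1,2-dioxan-3-yl]ethan-1-ol | CC/C=C/[C@H](CC)C[C@H](C)C[C@]1(CC)C[C@H](CC)[C@H](CCO)OO1 | intermediate
37 | 2-[(3S,4S,6R)-4,6-diethyl-6-[(2S,4R,5E)-4-ethyl-2-methyloct-5-en-1-yl]-1,2-dioxan-3-yl]acetaldehyde | CC/C=C/[C@H](CC)C[C@H](C)C[C@]1(CC)C[C@H](CC)[C@H](CC=O)OO1 | intermediate
38 | 2-[(3S,4S,6R)-4,6-diethyl-6-[(2S,4R,5E)-4-ethyl-2-methyloct-5-en-1-yl]-1,2-dioxan-3-yl]acetic acid | CC/C=C/[C@H](CC)C[C@H](C)C[C@]1(CC)C[C@H](CC)[C@H](CC(=O)O)OO1 | target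

**Step count**

Total: 23 steps. Longest linear sequence: 16 steps (propane-1,3-diol to the target through steps 7, 8 and 10–23). The side chain branch (steps 1, 2, 4–6) joins at step 16.

**Steps most likely to fail**

Step 21 (key step). The N–N coupling may run between molecules instead of within one. The oxyl radical pair may also be lost to β-scission at C6, 1,5-hydrogen transfer or disproportionation through the C3–H bond before the O–O bond forms. The fallback uses known peroxide chemistry, sets out from 29 and rejoins the route at 35. Mitsunobu inversion of 29 (4-nitrobenzoic acid, PPh3, DIAD) should give the (3R)-4-nitrobenzoate F1. Methanolysis (K2CO3, MeOH) should give the (3R)-alcohol F2, and MsCl/Et3N the (3R)-mesylate F3. Cobalt-catalysed hydrosilylperoxidation (Mukaiyama–Isayama conditions: Co(thd)2, O2, Et3SiH) should then add the triethylsilylperoxy group to tertiary C6 of the trisubstituted alkene, without facial control, to give the silyl peroxide F4 as both C6 epimers. The less reactive 1,2-disubstituted C11–C12 alkene is spared by limiting the silane. Fluoride (TBAF) frees the peroxide anion, which displaces the C3 mesylate with inversion (6-exo-tet) to give 35 together with its C6 epimer F5, to be separated by chromatography. This fallback gives up the control of C6 that the main route has.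

Step 20. Amination may stop at the mono-aminooxy stage because the tertiary C6 alkoxide is hindered, or the strongly basic dialkoxide may decompose before both oxygens are aminated. The fallback sets out from 31 and rejoins at 32, aminating one oxygen at a time with a smaller nitrogen electrophile. TESCl/imidazole should silylate only the secondary C3 hydroxyl to give the mono-silyl ether F6. The tertiary potassium alkoxide alone (KH, THF) is then aminated with monochloramine (NH2Cl in MTBE) to give the C6-aminooxy silyl ether F7. PPTS/MeOH removes the silyl group to give the C6-aminooxy C3-alcohol F8, and the C3 alkoxide is aminated in the same way (KH, NH2Cl) to reach 32.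

Step 18. Oxygen delivery may show poor facial selectivity if the chair-like vanadate transition state, which must place the C3 arm axial, is not clearly preferred. The acid-sensitive epoxy alcohol may also cyclise to a tetrahydrofuran on the vanadium centre. The fallback sets out from 29 and rejoins at 30 under reagent control. It is an asymmetric dioxirane epoxidation (Shi epoxidation) of 29 with the D-fructose-derived ketone 1,2:4,5-di-O-isopropylidene-β-D-erythro-2,3-hexodiulo-2,6-pyranose, KHSO5 and K2CO3 in MeCN/dimethoxymethane/H2O at 0 °C. Its spiro transition state delivers oxygen to the face of an (E)-trisubstituted alkene that gives the (5R,6R)-epoxide. The oxidant is kept limiting so that the more electron-rich trisubstituted alkene reacts before the C11–C12 alkene. No new compound arises.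

**Further compounds**

F1 | step 21 | (3R,4S,5E,8S,10R,11E)-4,6,10-triethyl-8-methyl-1-[(triisopropylsilyl)oxy]tetradeca-5,11-dien-3-yl 4-nitrobenzoate | CC/C=C/[C@H](CC)C[C@H](C)C/C(CC)=C/[C@H](CC)[C@@H](CCO[Si](C(C)C)(C(C)C)C(C)C)OC(=O)c1ccc(cc1)[N+](=O)[O-]
F2 | step 21 | (3R,4S,5E,8S,10R,11E)-4,6,10-triethyl-8-methyl-1-[(triisopropylsilyl)oxy]tetradeca-5,11-dien-3-ol | CC/C=C/[C@H](CC)C[C@H](C)C/C(CC)=C/[C@H](CC)[C@@H](CCO[Si](C(C)C)(C(C)C)C(C)C)O
F3 | step 21 | (3R,4S,5E,8S,10R,11E)-4,6,10-triethyl-8-methyl-1-[(triisopropylsilyl)oxy]tetradeca-5,11-dien-3-yl methanesulfonate | CC/C=C/[C@H](CC)C[C@H](C)C/C(CC)=C/[C@H](CC)[C@@H](CCO[Si](C(C)C)(C(C)C)C(C)C)OS(C)(=O)=O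
F4 | step 21 | (3R,4S,8S,10R,11E)-4,6,10-triethyl-8-methyl-6-[(triethylsilyl)peroxy]-1-[(triisopropylsilyl)oxy]tetradec-11-en-3-yl methanesulfonate (both C6 epimers) | CC/C=C/[C@H](CC)C[C@H](C)CC(CC)(OO[Si](CC)(CC)CC)C[C@H](CC)[C@@H](CCO[Si](C(C)C)(C(C)C)C(C)C)OS(C)(=O)=O
F5 | step 21 | triisopropyl{2-[(3S,4S,6S)-4,6-diethyl-6-[(2S,4R,5E)-4-ethyl-2-methyloct-5-en-1-yl]-1,2-dioxan-3-yl]ethoxy}silane (C6 epimer of 35) | CC/C=C/[C@H](CC)C[C@H](C)C[C@@]1(CC)C[C@H](CC)[C@H](CCO[Si](C(C)C)(C(C)C)C(C)C)OO1
F6 | step 20 | (3S,4S,6R,8S,10R,11E)-4,6,10-triethyl-8-methyl-3-[(triethylsilyl)oxy]-1-[(triisopropylsilyl)oxy]tetradec-11-en-6-ol | CC/C=C/[C@H](CC)C[C@H](C)C[C@](O)(CC)C[C@H](CC)[C@H](CCO[Si](C(C)C)(C(C)C)C(C)C)O[Si](CC)(CC)CC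
F7 | step 20 | (3S,4S,6R,8S,10R,11E)-6-(aminooxy)-4,6,10-triethyl-8-methyl-3-[(triethylsilyl)oxy]-1-[(triisopropylsilyl)oxy]tetradec-11-ene | CC/C=C/[C@H](CC)C[C@H](C)C[C@](ON)(CC)C[C@H](CC)[C@H](CCO[Si](C(C)C)(C(C)C)C(C)C)O[Si](CC)(CC)CC
F8 | step 20 | (3S,4S,6R,8S,10R,11E)-6-(aminooxy)-4,6,10-triethyl-8-methyl-1-[(triisopropylsilyl)oxy]tetradec-11-en-3-ol | CC/C=C/[C@H](CC)C[C@H](C)C[C@](ON)(CC)C[C@H](CC)[C@H](CCO[Si](C(C)C)(C(C)C)C(C)C)O
F0 | step 18 | none | none
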